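The ratio of starting material left to starting material charged stops falling in birch, the asked flask, and the mean of its last three readings gives 51.3 %. I call this s, the survival per dose of catalyst, where one dose is the catalyst charge of birch.

| flask | starting material | second substrate | capture agent | free catalyst | temperature | remark | time |
|---|---|---|---|---|---|---|---|
| birch | 0.26 M | 0.52 M | 0.078 M | 4.4 mM | 100 °C | the very flask that is asked about, followed so far |  |
| cedar | 0.39 M | 0.52 M | 0.078 M | 4.4 mM | 85 °C | run made earlier |  |
| flask | 0.26 M | 0.520 M | 0.0780 M | 4.4 mM | 100 °C |  | 5.0 h |

| run | time / min | target / % | starting material / % |
|---|---|---|---|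
| birch | 40.0 | 44.9 | 55.4 |
| birch | 80.0 | 46.7 | 51.8 |
| birch | 120 | 46.6 | 51.0 |
| birch | 150 | 45.4 | 51.8 |
| birch | 180 | 45.2 | 51.0 |
| cedar | 8.00 | 4.6 | 94.5 |
| cedar | 15.0 | 8.6 | 90.2 |
| cedar | 25.0 | 13.7 | 85.9 |
| cedar | 30.0 | 15.5 | 83.1 |
| cedar | 40.0 | 20.0 | 79.2 |

(scatter of a reading: 0.5 percentage points)

- red: change nothing and wait 1.5 h more
- violet: at 5.0 h add free catalyst, 100 % of the amount charged, then wait 1.5 h
- grey: at 5.0 h take out 90 % of the target then present, then wait 1.5 h
- amber: at 5.0 h raise the temperature by 15 K, then wait 1.5 h

- target taken out counts as made
- steps thought possible: catalyst intermediate B -> free catalyst + second product; catalyst intermediate B + capture agent -> trapped intermediate; catalyst intermediate A -> free catalyst + target; starting material + free catalyst <-> catalyst intermediate A; target -> over-reaction product; second substrate + free catalyst <-> catalyst intermediate B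
- additions bring no volume worth counting

- target, in percent of the starting material first charged, at 5.0 h
- the remedy with the largest gain of target, or "none" below 2 percentage points (red / violet / grey / amber / none)
- target present, with what was taken out counted in, in percent of the starting material first charged, after violet
- target present, with what was taken out counted in, in percent of the starting material first charged, after amber

Cedar shares its second substrate, capture agent and catalyst with birch, but it holds more starting material and runs colder, so it is a different flask in two settings. Birch gains 1.8 percentage points of target from 40.0 min to 80.0 min, while cedar gains 4.5 points in the shorter stretch from 30.0 min to 40.0 min. Cedar's target is still rising up to its last reading, which shows 79.2 % of starting material, so its readings end on a working catalyst and give no s of their own.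

Birch does not stop at an equilibrium, since the step from catalyst intermediate A to free catalyst and target has no way back. I read its stall as catalyst lost to trapped intermediate, because capture agent is charged far above catalyst. With 51.3 % of starting material unused in birch, I take it that the catalyst is lost while starting material is still there.

Starting material and second substrate share the free catalyst, and the listed loss runs through catalyst intermediate B. Per catalyst lost, the starting material consumed is therefore proportional to its concentration, so a dose removes a fixed fraction, not a fixed amount. This needs second substrate to stay near its charge, which I assume, and capture agent too, of which a dose can take at most 5.64 %.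

Target falls slowly after the stall, and carrying its drift from 80.0 min to 180 min forward gives 43.4 % at 5.0 h. Violet, a second dose, turns the fraction of s that is used into target, a gain of 25 points, so I expect about 68.4 %. Red, grey and amber add no working catalyst, so I expect target no higher than now, and for amber lower by an amount I do not reckon here.

The forecast says 42.3 % now, violet as best, 36 % after amber and 64 % after violet, which is less than my figure, holding that “fresh catalyst removes about half the remaining starting material”.

The flask gives 42.8 % now and violet as best, with a gain of 27 points, 69.3 % after violet and 35.0 % after amber.

    catalyst intermediate B → free catalyst + second product (k = 0.249 /s, Ea = 84.0 kJ/mol)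
    catalyst intermediate B + capture agent → trapped intermediate (k = 0.192 /M/s, Ea = 68.0 kJ/mol)
    catalyst intermediate A → free catalyst + target (k = 0.0382 /s, Ea = 100 kJ/mol)
    starting material + free catalyst ⇌ catalyst intermediate A (K = 19.0 /M, k = 6.75 /M/s, Ea = 52.0 kJ/mol, ΔH = −90.0 kJ/mol)
    target → over-reaction product (k = 7.81 × 10⁻⁶ /s, Ea = 125 kJ/mol)
    second substrate + free catalyst ⇌ catalyst intermediate B (K = 0.646 /M, k = 3.17 /M/s, Ea = 53.0 kJ/mol, ΔH = −50.0 kJ/mol)
    (constants at 100 °C)

The neighbouring flask is the asked flask with 0.018 M of free catalyst, which is 4.09 doses. Raising s to that power leaves 6.50 % of starting material, so I expect target, not starting material, to hold most of the charge. At 300 min that flask holds 1.0 % of starting material, less than the reckoning, and its second substrate is down to 31 % of charge, against 85 % in the asked flask. Its target stands at 86.3 %.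

All runs come from a simulation for an exercise; scatter was added.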